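Numbering used: 3,7-dioxabicyclo[3.3.0]octane with C1–H and C5–OH as bridgeheads; ring A = C1–C2(aryl, exo)–O3–C4–C5, ring B = C5–C6(aryl, endo)–O7–C8–C1.
Retrosynthesis: cut the aryl–C2 bond (veratrole plus the lactol-derived oxocarbenium ion of ring A); take C2 back to a lactone carbonyl and C1–H to C1–CO2Me; cut the O3–C2 acyl bond and the C4–O/C5–O bonds (osmylation of an exocyclic alkene); cut C1–C5 and O7–C8 (oxa-Michael/Conia-ene annulation); last the C6–alkyne bond.
Forward: alkynylation of veratraldehyde, ring B by annulation with dimethyl methylenemalonate, ring A as a γ-lactone by dihydroxylation–lactonisation, loss of the helper ester, lactol, arylation.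
Stereochemistry: C6 from a catalytic asymmetric alkynylation; C5 by osmylation anti to the C6 aryl; C1 by the forced cis ring fusion; C2 by attack on the convex face.
Enabling feature: the ring oxygen O3 stabilises a cation at C2, and ring B with the endo aryl on C6 closes the concave face of the cis-fused bicycle, so only the exo face of C2 is open; veratrole reacts para to a methoxy group, which gives the 3,4-dimethoxyphenyl pattern.
Helpers: the second ester on C1 (activates the carbocyclisation, removed by Krapcho reaction) and the lactone oxidation level at C2 (lowered to the lactol just before the arylation).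

Key step: step 6

Assumption: the ligand antipode in step 1 is the one that delivers the (R)-carbinol; if the sense of induction is the other way round, the other antipode is taken. Dimethyl methylenemalonate is bought stabilised and distilled before use.

Step 1
Reactants: 1 3,4-dimethoxybenzaldehyde (veratraldehyde); 2 ethynyltrimethylsilane
Product: 4 (R)-1-(3,4-dimethoxyphenyl)prop-2-yn-1-ol, via silylated carbinol 3 (not isolated)
Conditions: 2 (3 equiv), Me2Zn (3 equiv), ProPhenol ligand (10 mol %), Ph3PO (20 mol %), toluene, 4 °C; aq. NH4Cl; then K2CO3, MeOH, rt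
Reagents that add atoms: none
Why: Zinc–ProPhenol-catalysed asymmetric alkynylation of an aryl aldehyde should set C6 by catalyst control, and K2CO3/MeOH protodesilylation then frees the terminal alkyne without touching the carbinol centre.

Step 2
Reactants: 4 (R)-1-(3,4-dimethoxyphenyl)prop-2-yn-1-ol; 5 dimethyl methylenemalonate
Product: 7 dimethyl (5S)-5-(3,4-dimethoxyphenyl)-4-methylideneoxolane-3,3-dicarboxylate, via oxa-Michael adduct 6 (not isolated)
Conditions: t-BuOK (10 mol %), THF, 0 °C, slow addition of 5 (1.2 equiv); then CuI (5 mol %), rt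
Reagents that add atoms: none
Why: Oxa-Michael addition of the propargylic alkoxide to the methylenemalonate followed by copper-catalysed Conia-ene-type 5-exo-dig carbocyclisation of the malonate onto the terminal alkyne should build ring B with its exocyclic methylene, creating no new stereocentre and leaving C6 untouched under the malonate-buffered conditions.

Step 3
Reactants: 7 dimethyl (5S)-5-(3,4-dimethoxyphenyl)-4-methylideneoxolane-3,3-dicarboxylate
Product: 9 methyl (1S,5S,6S)-6-(3,4-dimethoxyphenyl)-5-hydroxy-2-oxo-3,7-dioxabicyclo[3.3.0]octane-1-carboxylate (cis-fused; aryl endo; OH and CO2Me on the convex face), via diol diester 8 (not isolated)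
Conditions: OsO4 (2 mol %), NMO (1.5 equiv), acetone/H2O, rt; aq. Na2SO3; then PPTS (cat.), CH2Cl2, rt
Reagents that add atoms: N-methylmorpholine N-oxide, C[N+]1([O-])CCOCC1; water, O
Why: Upjohn dihydroxylation should add OsO4 to the exocyclic alkene from the ring face anti to the neighbouring aryl group, so that the new C5–OH is trans and the CH2OH cis to the aryl, and the ester that is cis to the CH2OH then closes the γ-lactone (ring A), which fixes the cis ring fusion and tells the two esters apart.

Step 4
Reactants: 9 methyl (1S,5S,6S)-6-(3,4-dimethoxyphenyl)-5-hydroxy-2-oxo-3,7-dioxabicyclo[3.3.0]octane-1-carboxylate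
Product: 10 (1S,5S,6S)-6-(3,4-dimethoxyphenyl)-5-hydroxy-3,7-dioxabicyclo[3.3.0]octan-2-one
Conditions: LiCl (3 equiv), H2O (2 equiv), DMSO, 130 °C
Reagents that add atoms: none
Why: Krapcho demethoxycarbonylation of the malonate-type α-carbomethoxy lactone should remove the helper ester, and protonation of the lactone enolate at the ring-fusion carbon can only give the cis-fused bicycle, which sets C1.

Step 5
Reactants: 10 (1S,5S,6S)-6-(3,4-dimethoxyphenyl)-5-hydroxy-3,7-dioxabicyclo[3.3.0]octan-2-one
Product: 11 (1S,5S,6S)-6-(3,4-dimethoxyphenyl)-3,7-dioxabicyclo[3.3.0]octane-2,5-diol (lactol, both C2 epimers)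
Conditions: i-Bu2AlH (2.5 equiv), CH2Cl2, −78 °C; aq. potassium sodium tartrate
Reagents that add atoms: none
Why: Partial reduction of a γ-lactone with i-Bu2AlH at low temperature should stop at the lactol because the tetrahedral aluminium hemiacetal is stable until work-up, with one extra equivalent consumed by the tertiary hydroxyl.

Step 6
Reactants: 11 (1S,5S,6S)-6-(3,4-dimethoxyphenyl)-3,7-dioxabicyclo[3.3.0]octane-2,5-diol; 12 1,2-dimethoxybenzene (veratrole)
Product: 14 (1R,2S,5S,6S)-2,6-bis(3,4-dimethoxyphenyl)-3,7-dioxabicyclo[3.3.0]octan-5-ol (target; C2 aryl exo, C6 aryl endo), via bicyclic oxocarbenium ion 13 (not isolated)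
Conditions: 12 (6 equiv), BF3·OEt2 (1.5 equiv), 4 Å MS, CH2Cl2, −78 to −20 °C; aq. NaHCO3
Reagents that add atoms: none
Why: BF3 ionises the lactol C2–OH to the oxocarbenium ion 13, whose charge at C2 is carried by the O3 lone pair; veratrole attacks through the position para to a methoxy group and the Wheland intermediate rearomatises. The closest known reaction type is the Friedel–Crafts C-arylation of lactol-derived cyclic oxocarbenium ions, as in aryl C-glycoside synthesis and in the acid-mediated conversion of sesamolin (through the samin cation) into sesaminol. No ring is closed here; rings A and B are already in place and both lactol epimers converge on the same cation. The new stereocentre C2 is controlled by the cis-fused bicycle: ring B and the endo aryl on C6 block the concave face, so the arene enters on the convex face and the new aryl ends exo, cis to H1. The step needs regioselectivity on veratrole (secured by the para-directing methoxy group and the hindered ortho positions), exo selectivity (secured by the bicycle) and ionisation at the hemiacetal carbon C2 in preference to the benzylic ether carbon C6 (secured by the much easier ionisation of a hemiacetal, the deactivating β-oxygen at C5 and the low temperature). Excess arene should make capture of the cation faster than loss of the C1 proton.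

Compound list
1 | 3,4-dimethoxybenzaldehyde (veratraldehyde) | COc1ccc(C=O)cc1OC | starting material
2 | ethynyltrimethylsilane | C#C[Si](C)(C)C | starting material
3 | (S)-1-(3,4-dimethoxyphenyl)-3-(trimethylsilyl)prop-2-yn-1-ol (same spatial arrangement as 4; the descriptor changes with the silyl group) | C[Si](C)(C)C#C[C@@H](O)c1ccc(OC)c(OC)c1 | intermediate
4 | (R)-1-(3,4-dimethoxyphenyl)prop-2-yn-1-ol | C#C[C@@H](O)c1ccc(OC)c(OC)c1 | intermediate
5 | dimethyl methylenemalonate | C=C(C(=O)OC)C(=O)OC | starting material
6 | dimethyl 2-({[(1R)-1-(3,4-dimethoxyphenyl)prop-2-yn-1-yl]oxy}methyl)malonate | C#C[C@@H](OCC(C(=O)OC)C(=O)OC)c1ccc(OC)c(OC)c1 | intermediate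
7 | dimethyl (5S)-5-(3,4-dimethoxyphenyl)-4-methylideneoxolane-3,3-dicarboxylate | COC(=O)C1(C(=O)OC)CO[C@@H](c2ccc(OC)c(OC)c2)C1=C | intermediate
8 | dimethyl (4S,5S)-5-(3,4-dimethoxyphenyl)-4-hydroxy-4-(hydroxymethyl)oxolane-3,3-dicarboxylate (OH trans, CH2OH cis to the aryl) | COC(=O)C1(C(=O)OC)CO[C@@H](c2ccc(OC)c(OC)c2)[C@@]1(O)CO | intermediate
9 | methyl (1S,5S,6S)-6-(3,4-dimethoxyphenyl)-5-hydroxy-2-oxo-3,7-dioxabicyclo[3.3.0]octane-1-carboxylate | O=C1OC[C@@]2(O)[C@]1(C(=O)OC)CO[C@H]2c1ccc(OC)c(OC)c1 | intermediate
10 | (1S,5S,6S)-6-(3,4-dimethoxyphenyl)-5-hydroxy-3,7-dioxabicyclo[3.3.0]octan-2-one | O=C1OC[C@@]2(O)[C@@H]1CO[C@H]2c1ccc(OC)c(OC)c1 | intermediate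
11 | (1S,5S,6S)-6-(3,4-dimethoxyphenyl)-3,7-dioxabicyclo[3.3.0]octane-2,5-diol (both C2 epimers) | OC1OC[C@@]2(O)[C@@H]1CO[C@H]2c1ccc(OC)c(OC)c1 | intermediate
12 | 1,2-dimethoxybenzene (veratrole) | COc1ccccc1OC | starting material
13 | (1S,5S,6S)-6-(3,4-dimethoxyphenyl)-5-hydroxy-3,7-dioxabicyclo[3.3.0]oct-2-en-3-ium (C2=O3 oxocarbenium ion) | [CH]1=[O+]C[C@@]2(O)[C@@H]1CO[C@H]2c1ccc(OC)c(OC)c1 | intermediate
14 | (1R,2S,5S,6S)-2,6-bis(3,4-dimethoxyphenyl)-3,7-dioxabicyclo[3.3.0]octan-5-ol | COc1ccc([C@H]2OC[C@@]3(O)[C@@H]2CO[C@H]3c2ccc(OC)c(OC)c2)cc1OC | target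

Total step count: 6. Longest linear sequence: 6 steps (1 to 14); veratrole 12 enters in the last step.

Steps most likely to fail

Step 6. The oxocarbenium ion may lose the C1 proton and then the tertiary hydroxyl, which aromatises ring A to a furan. The acid may also ionise the benzylic C6–O7 bond, leading to epimerisation or cyclolignan-type ring closure. The fallback sets out from 11 and forms the O3–C2 bond last instead of the aryl–C2 bond. Excess 3,4-dimethoxyphenylmagnesium bromide (THF, 0 °C to rt) adds to the open hydroxy-aldehyde tautomer of the lactol and gives (3,4-dimethoxyphenyl)[(3R,4S,5S)-5-(3,4-dimethoxyphenyl)-4-hydroxy-4-(hydroxymethyl)oxolan-3-yl]methanol F1 as a mixture of carbinol epimers. Catalytic camphorsulfonic acid in CH2Cl2 at 0 °C should then ionise the electron-rich benzylic carbinol, and the primary C4 hydroxyl closes ring A in the 5-exo mode with the aryl group exo; both epimers converge through the same cation. The fallback comes back to the route at 14.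

Step 2. The methylenemalonate may oligomerise anionically before the alkoxide adds cleanly, and the base may start propargyl–allenyl isomerisation with erosion of enantiopurity. The fallback sets out from 4 and reverses the polarity of the O–CH2–C(malonate) construction. NaH, MeSCH2Cl and NaI in THF at 0 °C give the methylthiomethyl ether 4-[(1R)-1-[(methylsulfanyl)methoxy]prop-2-yn-1-yl]-1,2-dimethoxybenzene F2. SO2Cl2 with cyclohexene as sulfenyl chloride trap (CH2Cl2, −78 °C) converts it into the chloromethyl ether 4-[(1R)-1-(chloromethoxy)prop-2-yn-1-yl]-1,2-dimethoxybenzene F3. Sodium dimethyl malonate in THF at 0 °C is alkylated by F3. The fallback comes back to the route at 6, now isolated, which is cyclised with t-BuOK/CuI as in step 2.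

Step 4. The lactone enolate formed at high temperature may expel the tertiary hydroxyl by β-elimination or open by retro-aldol cleavage of the C1–C5 bond. The fallback sets out from 9 and decarboxylates the free acid through its neutral enol instead of through an enolate. Me3SnOH in 1,2-dichloroethane at 70 °C cleaves the methyl ester under neutral conditions, and dilute acid work-up gives (1S,5S,6S)-6-(3,4-dimethoxyphenyl)-5-hydroxy-2-oxo-3,7-dioxabicyclo[3.3.0]octane-1-carboxylic acid F4. Warming F4 in toluene at 90 °C should release CO2 by the cyclic malonic-acid mechanism. The fallback comes back to the route at 10.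

Further compounds
F1 | step 6 | (3,4-dimethoxyphenyl)[(3R,4S,5S)-5-(3,4-dimethoxyphenyl)-4-hydroxy-4-(hydroxymethyl)oxolan-3-yl]methanol (both carbinol epimers) | OC(c1ccc(OC)c(OC)c1)[C@H]1CO[C@@H](c2ccc(OC)c(OC)c2)[C@@]1(O)CO
F2 | step 2 | 4-[(1R)-1-[(methylsulfanyl)methoxy]prop-2-yn-1-yl]-1,2-dimethoxybenzene | C#C[C@@H](OCSC)c1ccc(OC)c(OC)c1
F3 | step 2 | 4-[(1R)-1-(chloromethoxy)prop-2-yn-1-yl]-1,2-dimethoxybenzene | C#C[C@@H](OCCl)c1ccc(OC)c(OC)c1
F4 | step 4 | (1S,5S,6S)-6-(3,4-dimethoxyphenyl)-5-hydroxy-2-oxo-3,7-dioxabicyclo[3.3.0]octane-1-carboxylic acid | O=C1OC[C@@]2(O)[C@]1(C(=O)O)CO[C@H]2c1ccc(OC)c(OC)c1
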